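**Plan**

The target is (4R)-6-benzoyl-5,7-dihydroxy-8-prenyl-4-phenylchroman-2-one: a dihydropyranone ring (O1, C2, C3, C4, C4a, C8a) fused to a fully substituted phloroglucinol ring.
Retrosynthetic cuts, in order: C8–prenyl (through a C8–I bond); O1–C2, C2–C3 and C4–H of the lactone (back to a 2-(1-phenylethenyl)phenol and carbon monoxide); C4a–C(vinyl) (back to an o-iodophenol and a vinylboronate); the benzoyl C(=O)–Ph bond (back to an aldehyde and a phenyl Grignard reagent).
Enabling feature: C2 is an isolated carbonyl carbon between O1 and the C3 methylene, and C4 is a diarylmethine on C4a, next to the O1-bearing C8a; the lactone ring therefore equals a 1,1-diarylethylene with an ortho phenol, plus CO, plus one hydrogen at C4.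
Forward: the benzophenone is assembled, iodinated and vinylated; the lactone, the only ring made, closes in the carbonylation; the two methyl ethers are then cleaved, C8 is iodinated and the prenyl group is coupled last.
Stereochemistry: the single stereocentre C4 (R) comes from enantioselective hydropalladation by a chiral bisphosphine palladium hydride; C4 is β to the carbonyl, has no leaving group, and is not touched again.
Regiochemistry: O5 and O7 are methyl ethers during ring closure, so only O1 (para to the benzoyl group) can lactonise; C8 is the only free ring carbon when it is functionalised.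

Key step: step 5

Remark: the sense of induction of the ligand is not predicted here, so the antipode that gives 4R is to be fixed in a trial run; after step 6 every step is kept free of base, because a 5-phenoxide could shift the lactone acyl group from O1 to O5.

**Route**

Step 1
Reactants: 1 4-hydroxy-2,6-dimethoxybenzaldehyde; 2 phenylmagnesium bromide
Product: 3 4-[hydroxy(phenyl)methyl]-3,5-dimethoxyphenol (racemic)
Conditions: PhMgBr (2.5 equiv), THF, 0 °C → rt; pH 7 buffer
Reagents that add atoms: phenylmagnesium bromide (2), Br[Mg]c1ccccc1
Why: Grignard addition, in which the first equivalent forms the magnesium phenoxide and the second adds to the aldehyde; the carbinol stereocentre is removed in step 2 and the acid-sensitive product is used crude.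

Step 2
Reactants: 3 4-[hydroxy(phenyl)methyl]-3,5-dimethoxyphenol
Product: 4 (4-hydroxy-2,6-dimethoxyphenyl)(phenyl)methanone
Conditions: DDQ (1.05 equiv), 1,4-dioxane, rt
Reagents that add atoms: none
Why: DDQ oxidation of a p-hydroxybenzylic alcohol, in which hydride is abstracted from the benzylic carbon activated by the para hydroxyl and both ortho methoxy groups, under neutral conditions that avoid acid-induced quinone methide formation.

Step 3
Reactants: 4 (4-hydroxy-2,6-dimethoxyphenyl)(phenyl)methanone; 5 N-iodosuccinimide
Product: 6 (4-hydroxy-3-iodo-2,6-dimethoxyphenyl)(phenyl)methanone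
Conditions: NIS (1.0 equiv), MeCN, 0 °C
Reagents that add atoms: N-iodosuccinimide (5), O=C1CCC(=O)N1I
Why: Electrophilic aromatic iodination ortho to the free phenol; C3 and C5 are equivalent by symmetry, so one equivalent of reagent should give a single mono-iodide.

Step 4
Reactants: 6 (4-hydroxy-3-iodo-2,6-dimethoxyphenyl)(phenyl)methanone; 7 4,4,5,5-tetramethyl-2-(1-phenylethenyl)-1,3,2-dioxaborolane
Product: 8 [4-hydroxy-2,6-dimethoxy-3-(1-phenylethenyl)phenyl](phenyl)methanone
Conditions: Pd(OAc)2 (5 mol%), SPhos (10 mol%), K3PO4, 1,4-dioxane/H2O, 80 °C, degassed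
Reagents that add atoms: 4,4,5,5-tetramethyl-2-(1-phenylethenyl)-1,3,2-dioxaborolane (7), C=C(B1OC(C)(C)C(C)(C)O1)c1ccccc1
Why: Suzuki–Miyaura coupling; a bulky electron-rich biarylphosphine suits an aryl iodide flanked by two oxygens, and the free phenol is tolerated as its phenoxide.

Step 5
Reactants: 8 [4-hydroxy-2,6-dimethoxy-3-(1-phenylethenyl)phenyl](phenyl)methanone; 9 carbon monoxide
Product: 10 (4R)-6-benzoyl-5,7-dimethoxy-4-phenylchroman-2-one
Conditions: Pd(OAc)2 (5 mol%), chiral bisphosphine L* (DTBM-SEGPHOS or a P-chiral WingPhos-type ligand, antipode chosen for 4R; 6 mol%), TsOH·H2O (10 mol%), CO (40 bar), DCE, 70 °C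
Reagents that add atoms: carbon monoxide (9), [C-]#[O+]
Why: A cationic palladium hydride carrying the chiral bisphosphine (from Pd(0) and TsOH) inserts the 1,1-diarylethylene of 8 with hydride to the diaryl carbon (C4) and palladium to the terminal CH2 (C3); CO then inserts into the primary alkyl–Pd bond to form C2–C3, and the neighbouring phenol attacks the acyl palladium to form O1–C2 and return Pd–H. The closest known reaction type is the palladium-hydride hydroesterification (alkoxycarbonylation) of alkenes, in its intramolecular asymmetric form that turns 2-(1-arylvinyl)phenols into 4-aryl-3,4-dihydrocoumarins. The lactone ring closes as a 6-exo-trig acyl substitution by the phenolic oxygen on the acyl–Pd carbon. The C4 stereocentre is set in the hydropalladation by the ligand, which delivers hydride to one enantiotopic face of an alkene whose two aryl groups differ strongly in shape (a flat phenyl against a perpendicular, doubly ortho-substituted ring). Three selectivities are needed: palladium at the terminal carbon, secured because the alternative places palladium on a quaternary diarylmethyl carbon; lactonisation through O1 only, secured because the other ortho oxygen and O7 are methyl ethers; and face selectivity, which rests on the ligand. The ketone, the aryl ethers and the aromatic rings should be inert to Pd–H and CO under these conditions.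

Step 6
Reactants: 10 (4R)-6-benzoyl-5,7-dimethoxy-4-phenylchroman-2-one
Product: 11 (4R)-6-benzoyl-5,7-dihydroxy-4-phenylchroman-2-one
Conditions: BBr3 (5 equiv), CH2Cl2, −78 → 0 °C; H2O
Reagents that add atoms: none
Why: Lewis-acid ether cleavage (BBr3 demethylation); both methoxy groups lie ortho to the benzoyl carbonyl, which chelates boron and speeds their cleavage, while the aryl lactone and the heteroatom-free C4 methine should be untouched at or below 0 °C.

Step 7
Reactants: 11 (4R)-6-benzoyl-5,7-dihydroxy-4-phenylchroman-2-one; 5 N-iodosuccinimide
Product: 12 (4R)-6-benzoyl-5,7-dihydroxy-8-iodo-4-phenylchroman-2-one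
Conditions: NIS (1.05 equiv), MeCN, 0 °C, dark
Reagents that add atoms: N-iodosuccinimide (5), O=C1CCC(=O)N1I
Why: Electrophilic aromatic iodination at C8, the only unsubstituted carbon of the phloroglucinol ring, under neutral conditions that leave the 5-hydroxy lactone as it is.

Step 8
Reactants: 12 (4R)-6-benzoyl-5,7-dihydroxy-8-iodo-4-phenylchroman-2-one; 13 tributyl(3-methylbut-2-en-1-yl)stannane
Product: 14 (4R)-6-benzoyl-5,7-dihydroxy-8-(3-methylbut-2-en-1-yl)-4-phenylchroman-2-one
Conditions: Pd(PPh3)4 (10 mol%), toluene, 90 °C, degassed
Reagents that add atoms: tributyl(3-methylbut-2-en-1-yl)stannane (13), CCCC[Sn](CCCC)(CCCC)CC=C(C)C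
Why: Stille coupling under base-free conditions; allylic stannanes transfer to aryl palladium through the less substituted carbon, so the linear prenyl group should result, and C4 takes no part.

**Compound list**

1 | 4-hydroxy-2,6-dimethoxybenzaldehyde | COc1cc(O)cc(OC)c1C=O | starting material
2 | phenylmagnesium bromide | Br[Mg]c1ccccc1 | starting material
3 | 4-[hydroxy(phenyl)methyl]-3,5-dimethoxyphenol (racemic) | COc1cc(O)cc(OC)c1C(O)c1ccccc1 | intermediate
4 | (4-hydroxy-2,6-dimethoxyphenyl)(phenyl)methanone | COc1cc(O)cc(OC)c1C(=O)c1ccccc1 | intermediate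
5 | N-iodosuccinimide | O=C1CCC(=O)N1I | starting material
6 | (4-hydroxy-3-iodo-2,6-dimethoxyphenyl)(phenyl)methanone | COc1cc(O)c(I)c(OC)c1C(=O)c1ccccc1 | intermediate
7 | 4,4,5,5-tetramethyl-2-(1-phenylethenyl)-1,3,2-dioxaborolane | C=C(B1OC(C)(C)C(C)(C)O1)c1ccccc1 | starting material
8 | [4-hydroxy-2,6-dimethoxy-3-(1-phenylethenyl)phenyl](phenyl)methanone | C=C(c1ccccc1)c1c(O)cc(OC)c(C(=O)c2ccccc2)c1OC | intermediate
9 | carbon monoxide | [C-]#[O+] | starting material
10 | (4R)-6-benzoyl-5,7-dimethoxy-4-phenylchroman-2-one | O=C1C[C@H](c2ccccc2)c2c(OC)c(C(=O)c3ccccc3)c(OC)cc2O1 | intermediate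
11 | (4R)-6-benzoyl-5,7-dihydroxy-4-phenylchroman-2-one | O=C1C[C@H](c2ccccc2)c2c(O)c(C(=O)c3ccccc3)c(O)cc2O1 | intermediate
12 | (4R)-6-benzoyl-5,7-dihydroxy-8-iodo-4-phenylchroman-2-one | O=C1C[C@H](c2ccccc2)c2c(O)c(C(=O)c3ccccc3)c(O)c(I)c2O1 | intermediate
13 | tributyl(3-methylbut-2-en-1-yl)stannane | CCCC[Sn](CCCC)(CCCC)CC=C(C)C | starting material
14 | (4R)-6-benzoyl-5,7-dihydroxy-8-(3-methylbut-2-en-1-yl)-4-phenylchroman-2-one | CC(C)=CCc1c(O)c(C(=O)c2ccccc2)c(O)c2c1OC(=O)C[C@@H]2c1ccccc1 | target

**Summary and risks**

Total step count: 8. Longest linear sequence: 8 steps (1 → 14).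

Steps most likely to fail:

Step 5. The two oxygen substituents flanking the vinyl group force the phloroglucinol ring out of the alkene plane, so hydropalladation may be slow and poorly face-selective, and acid-induced cationic dimerisation of the electron-rich alkene may outrun carbonylation. The fallback makes the C4 stereocentre by conjugate addition instead; it sets out from 4 and comes back at 10. Palladium acetate/trifluoroacetic acid-catalysed hydroarylation of ethyl propiolate at the carbon ortho to the free hydroxyl of 4, followed by spontaneous lactonisation through that same hydroxyl, should give 6-benzoyl-5,7-dimethoxy-2H-chromen-2-one F1. Rhodium(I)-catalysed asymmetric 1,4-addition of phenylboronic acid with a SEGPHOS-type bisphosphine (antipode chosen for 4R) in dioxane/water at 60 °C should then give 10.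

Step 8. The iodide sits between two oxygens and next to acidic phenols, so reduction of the C–I bond may compete with coupling, the prenyl group may be delivered through its tertiary carbon, and tin phenoxides formed by protonolysis of the stannane could trigger acyl exchange between O1 and O5. The fallback couples before the phenols are freed and builds the prenyl group by metathesis; it sets out from 10 and comes back at 14. Iodination of 10 with N-iodosuccinimide and catalytic trifluoroacetic acid in acetonitrile should give (4R)-6-benzoyl-8-iodo-5,7-dimethoxy-4-phenylchroman-2-one F2. Stille coupling with allyltributylstannane (Pd(PPh3)4, toluene, 100 °C), which has no regiochemical ambiguity, should give (4R)-6-benzoyl-5,7-dimethoxy-4-phenyl-8-(prop-2-en-1-yl)chroman-2-one F3. Boron tribromide at −78 → 0 °C, which monosubstituted allyl groups normally survive, should give (4R)-6-benzoyl-5,7-dihydroxy-4-phenyl-8-(prop-2-en-1-yl)chroman-2-one F4. Olefin cross-metathesis with excess 2-methylbut-2-ene and a second-generation ruthenium benzylidene catalyst (CH2Cl2, 40 °C, neutral) should then give 14.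

Step 6. Cleavage of the second ether may stall once the first phenoxide and the ketone are tied up as a boron chelate, and the Lewis acid may open the lactone or move its acyl group onto the newly freed 5-oxygen. The fallback removes the methyl groups before any lactone or stereocentre exists; it sets out from 4 and comes back at 11. Boron tribromide on 4 should give (2,4,6-trihydroxyphenyl)(phenyl)methanone F5. One equivalent of N-iodosuccinimide should give (2,4,6-trihydroxy-3-iodophenyl)(phenyl)methanone F6, and Suzuki–Miyaura coupling with 7 should give [2,4,6-trihydroxy-3-(1-phenylethenyl)phenyl](phenyl)methanone F7. Carbonylative lactonisation of F7 under the conditions of step 5 should give 11. Its lactone regiochemistry then rests only on the lower nucleophilicity of the hydroxyl hydrogen-bonded to the benzoyl group, and the isomeric lactone would have to be separated if it forms.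

**Further compounds**

F1 | step 5 | 6-benzoyl-5,7-dimethoxy-2H-chromen-2-one | O=C1C=Cc2c(OC)c(C(=O)c3ccccc3)c(OC)cc2O1
F2 | step 8 | (4R)-6-benzoyl-8-iodo-5,7-dimethoxy-4-phenylchroman-2-one | O=C1C[C@H](c2ccccc2)c2c(OC)c(C(=O)c3ccccc3)c(OC)c(I)c2O1
F3 | step 8 | (4R)-6-benzoyl-5,7-dimethoxy-4-phenyl-8-(prop-2-en-1-yl)chroman-2-one | O=C1C[C@H](c2ccccc2)c2c(OC)c(C(=O)c3ccccc3)c(OC)c(CC=C)c2O1
F4 | step 8 | (4R)-6-benzoyl-5,7-dihydroxy-4-phenyl-8-(prop-2-en-1-yl)chroman-2-one | O=C1C[C@H](c2ccccc2)c2c(O)c(C(=O)c3ccccc3)c(O)c(CC=C)c2O1
F5 | step 6 | (2,4,6-trihydroxyphenyl)(phenyl)methanone | O=C(c1ccccc1)c1c(O)cc(O)cc1O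
F6 | step 6 | (2,4,6-trihydroxy-3-iodophenyl)(phenyl)methanone | O=C(c1ccccc1)c1c(O)cc(O)c(I)c1O
F7 | step 6 | [2,4,6-trihydroxy-3-(1-phenylethenyl)phenyl](phenyl)methanone | C=C(c1ccccc1)c1c(O)cc(O)c(C(=O)c2ccccc2)c1O
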